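Retrosynthesis cuts first the aryl–acyl bond C4–C4a of ring C (intramolecular Friedel–Crafts acylation), then the benzylic ether bond O1–C2 (Mitsunobu), then the two aryl–prenyl bonds at C6 and C8 (ortho-lithiation/allylation).
Forward, ring A is completed first (resorcinol → bis-MOM ether → two directed lithiation/prenylations → diol 7), the C2–C3–C4 chain carrying ring B is then attached through O1, and ring C is closed last.
Enabling feature: in ring A, C4a is ortho to O1 and para to the free C7 hydroxyl, C6 and C8 carry the prenyl groups and C5 is meta to both oxygens, so the acyl carbon C4 tethered through C3–C2–O1 can only reach this one doubly activated carbon.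
The same prenyl pair shields the C7 hydroxyl, so O1 is etherified and C4a acylated with no protecting group on O7; the ring closure is run proton-free (acyl triflate, hindered pyridine) to spare the prenyl alkenes and the ionisable C2–O1 bond.
Stereochemistry: C2 is set as the R carbinol by asymmetric transfer hydrogenation of β-keto ester 8 and inverted to S in the Mitsunobu step; the ring closure makes or breaks no bond at C2.

Key step: step 8

Remark (assumption): atoms are numbered as in the flavanone (O1, C2, C3, C4, C4a, C5–C8, C8a; ring A = prenylated benzo ring, ring B = dimethoxyphenyl, ring C = pyranone), and the C7 hydroxyl, flanked by two prenyl groups, is assumed hindered enough to be carried unprotected from step 4 onward.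

Step 1
Reactants: 1 resorcinol (benzene-1,3-diol)
Product: 2 1,3-bis(methoxymethoxy)benzene
Conditions: NaH (2.4 equiv), DMF, 0 °C; MOMCl (2.4 equiv), 0 °C → rt
Reagents that add atoms: chloromethyl methyl ether (MOMCl), COCCl
Why: Williamson-type O-alkylation of the bis-phenoxide with the reactive α-chloro ether should give the bis-acetal, which protects both phenols and supplies the two directing groups for the lithiations.

Step 2
Reactants: 2 1,3-bis(methoxymethoxy)benzene
Product: 4 1,3-bis(methoxymethoxy)-2-(3-methylbut-2-en-1-yl)benzene, via aryllithium 3 (not isolated)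
Conditions: n-BuLi (1.1 equiv), THF, 0 °C → rt; then CuBr·SMe2 (10 mol %), prenyl bromide (1.2 equiv), −78 °C → rt
Reagents that add atoms: 1-bromo-3-methylbut-2-ene (prenyl bromide), CC(C)=CCBr
Why: Directed ortho-metalation removes the ring hydrogen flanked and chelated by both OMOM groups, and the aryllithium is allylated at the primary carbon of prenyl bromide (copper-assisted SN2 allylation, no allylic transposition expected).

Step 3
Reactants: 4 1,3-bis(methoxymethoxy)-2-(3-methylbut-2-en-1-yl)benzene
Product: 6 1,3-bis(methoxymethoxy)-2,4-bis(3-methylbut-2-en-1-yl)benzene, via aryllithium 5 (not isolated)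
Conditions: n-BuLi (1.2 equiv), TMEDA (1.2 equiv), THF, 0 °C; then CuBr·SMe2 (10 mol %), prenyl bromide (1.3 equiv), −78 °C → rt
Reagents that add atoms: 1-bromo-3-methylbut-2-ene (prenyl bromide), CC(C)=CCBr
Why: Second directed ortho-metalation: in 4 the only ring hydrogens next to an OMOM group are the two equivalent ones at C4/C6, so lithiation and SN2 prenylation can give only the 2,4-diprenyl isomer.

Step 4
Reactants: 6 1,3-bis(methoxymethoxy)-2,4-bis(3-methylbut-2-en-1-yl)benzene
Product: 7 2,4-bis(3-methylbut-2-en-1-yl)benzene-1,3-diol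
Conditions: p-TsOH·H2O (0.2 equiv), MeOH, 45 °C
Reagents that add atoms: none
Why: Acid-catalysed acetal exchange with methanol (MOM cleavage) frees both phenols, the catalytic sulfonic acid in methanol being chosen as too mild to add the new ortho hydroxyls across the prenyl double bonds.

Step 5
Reactants: 8 ethyl 3-(3,4-dimethoxyphenyl)-3-oxopropanoate
Product: 9 ethyl (3R)-3-(3,4-dimethoxyphenyl)-3-hydroxypropanoate
Conditions: RuCl[(R,R)-TsDPEN](p-cymene) (1 mol %), HCO2H/Et3N (5:2), 35 °C
Reagents that add atoms: none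
Why: Noyori–Ikariya asymmetric transfer hydrogenation of the aryl ketone, in which the (R,R)-TsDPEN ruthenium hydride is expected to deliver hydride to the face that gives the R benzylic carbinol (same sense as acetophenone to (R)-1-phenylethanol), so the stereocentre is set here under catalyst control.

Step 6
Reactants: 7 2,4-bis(3-methylbut-2-en-1-yl)benzene-1,3-diol; 9 ethyl (3R)-3-(3,4-dimethoxyphenyl)-3-hydroxypropanoate
Product: 10 ethyl (3S)-3-(3,4-dimethoxyphenyl)-3-[3-hydroxy-2,4-bis(3-methylbut-2-en-1-yl)phenoxy]propanoate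
Conditions: PPh3 (1.3 equiv), DIAD (1.3 equiv, slow addition), 7 (1.5 equiv), toluene, −20 °C → 0 °C
Reagents that add atoms: none
Why: Mitsunobu etherification, in which the alkoxyphosphonium of 9 is displaced with SN2 inversion (R to S) by the phenoxide of the C1 hydroxyl of 7, which has one ortho substituent, while the C3 hydroxyl between two prenyl groups should be too hindered to compete; toluene and low temperature keep a tight ion pair against ionisation.

Step 7
Reactants: 10 ethyl (3S)-3-(3,4-dimethoxyphenyl)-3-[3-hydroxy-2,4-bis(3-methylbut-2-en-1-yl)phenoxy]propanoate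
Product: 11 (3S)-3-(3,4-dimethoxyphenyl)-3-[3-hydroxy-2,4-bis(3-methylbut-2-en-1-yl)phenoxy]propanoic acid
Conditions: LiOH·H2O (3 equiv), THF/H2O (3:1), 0 °C → rt; then 1 M HCl to pH 3, 0 °C
Reagents that add atoms: lithium hydroxide, [Li+].[OH-]
Why: Saponification (acyl–oxygen cleavage by hydroxide) at low temperature, where the phenoxide formed on ring A makes the ring-A aryloxide a poorer leaving group and so should disfavour E1cB loss of the ether.

Step 8
Reactants: 11 (3S)-3-(3,4-dimethoxyphenyl)-3-[3-hydroxy-2,4-bis(3-methylbut-2-en-1-yl)phenoxy]propanoic acid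
Product: 14 (2S)-2-(3,4-dimethoxyphenyl)-7-hydroxy-6,8-bis(3-methylbut-2-en-1-yl)-2,3-dihydro-4H-chromen-4-one, via acid chloride 12 (not isolated), via acyl triflate 13 (not isolated)
Conditions: 1-chloro-N,N,2-trimethylprop-1-en-1-amine (1.1 equiv), CH2Cl2, 0 °C → rt; then 2,6-di-tert-butyl-4-methylpyridine (2.5 equiv), AgOTf (1.3 equiv), CH2Cl2 (0.01 M), −78 °C → −30 °C
Reagents that add atoms: none
Why: The α-chloroenamine converts the acid into acid chloride 12 without releasing acid, AgOTf exchanges chloride for triflate, and acyl triflate 13 (or the acylium ion derived from it) is attacked by C4a of ring A, the arenium ion giving up its proton to the hindered pyridine. This is an intramolecular Friedel–Crafts acylation through a carboxylic–triflic mixed anhydride, the closest known types being acid chloride/silver triflate acylations and the closure of 3-aryloxypropanoic acids to chroman-4-ones. Ring C closes in a 6-exo-trig mode at the acyl carbon (6-exo-dig if the free acylium reacts), with the C=O bond outside and the nucleophilic C4a=C8a bond inside the new ring. No stereocentre is formed, and C2 should keep its S configuration because no bond to C2 is made or broken and the buffered medium holds no protic acid to ionise the C2–O1 bond. The step needs site selectivity for C4a over C6′ of ring B (indanone closure), the hindered phenol oxygen and the prenyl alkenes; this is secured because C4a is ortho to O1 and para to the free C7 hydroxyl, C6 and C8 are blocked, the six-membered closure is favoured, and high dilution suppresses intermolecular O-acylation.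

Compound list
1 | resorcinol (benzene-1,3-diol) | Oc1cccc(O)c1 | starting material
2 | 1,3-bis(methoxymethoxy)benzene | COCOc1cccc(OCOC)c1 | intermediate
3 | [2,6-bis(methoxymethoxy)phenyl]lithium (formed in the flask) | [Li]c1c(OCOC)cccc1OCOC | intermediate
4 | 1,3-bis(methoxymethoxy)-2-(3-methylbut-2-en-1-yl)benzene | COCOc1cccc(OCOC)c1CC=C(C)C | intermediate
5 | [2,4-bis(methoxymethoxy)-3-(3-methylbut-2-en-1-yl)phenyl]lithium (formed in the flask) | [Li]c1ccc(OCOC)c(CC=C(C)C)c1OCOC | intermediate
6 | 1,3-bis(methoxymethoxy)-2,4-bis(3-methylbut-2-en-1-yl)benzene | COCOc1ccc(CC=C(C)C)c(OCOC)c1CC=C(C)C | intermediate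
7 | 2,4-bis(3-methylbut-2-en-1-yl)benzene-1,3-diol | Oc1ccc(CC=C(C)C)c(O)c1CC=C(C)C | intermediate
8 | ethyl 3-(3,4-dimethoxyphenyl)-3-oxopropanoate | CCOC(=O)CC(=O)c1ccc(OC)c(OC)c1 | starting material
9 | ethyl (3R)-3-(3,4-dimethoxyphenyl)-3-hydroxypropanoate | CCOC(=O)C[C@@H](O)c1ccc(OC)c(OC)c1 | intermediate
10 | ethyl (3S)-3-(3,4-dimethoxyphenyl)-3-[3-hydroxy-2,4-bis(3-methylbut-2-en-1-yl)phenoxy]propanoate | CCOC(=O)C[C@H](Oc1ccc(CC=C(C)C)c(O)c1CC=C(C)C)c1ccc(OC)c(OC)c1 | intermediate
11 | (3S)-3-(3,4-dimethoxyphenyl)-3-[3-hydroxy-2,4-bis(3-methylbut-2-en-1-yl)phenoxy]propanoic acid | OC(=O)C[C@H](Oc1ccc(CC=C(C)C)c(O)c1CC=C(C)C)c1ccc(OC)c(OC)c1 | intermediate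
12 | (3S)-3-(3,4-dimethoxyphenyl)-3-[3-hydroxy-2,4-bis(3-methylbut-2-en-1-yl)phenoxy]propanoyl chloride (formed in the flask) | ClC(=O)C[C@H](Oc1ccc(CC=C(C)C)c(O)c1CC=C(C)C)c1ccc(OC)c(OC)c1 | intermediate
13 | (3S)-3-(3,4-dimethoxyphenyl)-3-[3-hydroxy-2,4-bis(3-methylbut-2-en-1-yl)phenoxy]propanoyl trifluoromethanesulfonate (formed in the flask) | O=C(OS(=O)(=O)C(F)(F)F)C[C@H](Oc1ccc(CC=C(C)C)c(O)c1CC=C(C)C)c1ccc(OC)c(OC)c1 | intermediate
14 | (2S)-2-(3,4-dimethoxyphenyl)-7-hydroxy-6,8-bis(3-methylbut-2-en-1-yl)-2,3-dihydro-4H-chromen-4-one (IN0946) | COc1ccc([C@@H]2CC(=O)c3cc(CC=C(C)C)c(O)c(CC=C(C)C)c3O2)cc1OC | target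

Total step count: 8. Longest linear sequence: 7 steps (steps 1, 2, 3, 4, 6, 7, 8 from resorcinol); step 5 is the one-step side branch.

Steps most likely to fail

1. Step 8 (ring closure). What may go wrong: ionisation of the C2–O1 bond or retro-oxa-Michael loss of the phenol before acylation (racemisation by way of the chalcone), acid-triggered addition of the phenol to a prenyl alkene, or intermolecular O-acylation. Fallback (anionic instead of cationic closure of the same bond; sets out from 6, returns at 14): a third ortho-lithiation of 6 (n-BuLi, TMEDA, THF, 0 °C), now at the last ring position next to an OMOM group, should give [2,4-bis(methoxymethoxy)-3,5-bis(3-methylbut-2-en-1-yl)phenyl]lithium F1, which is quenched with I2 at −78 °C to 1-iodo-2,4-bis(methoxymethoxy)-3,5-bis(3-methylbut-2-en-1-yl)benzene F2. Acetal cleavage as in step 4 should give 4-iodo-2,6-bis(3-methylbut-2-en-1-yl)benzene-1,3-diol F3. Mitsunobu coupling with 9 as in step 6, expected at the more acidic iodine-flanked hydroxyl, should give ethyl (3S)-3-(3,4-dimethoxyphenyl)-3-[3-hydroxy-6-iodo-2,4-bis(3-methylbut-2-en-1-yl)phenoxy]propanoate F4, and saponification as in step 7 the corresponding (3S)-propanoic acid F5. With t-BuLi (4.2 equiv) in THF at −90 °C both OH groups are deprotonated and iodine is exchanged for lithium to give the trilithiated aryllithium carboxylate F6, whose aryl carbanion adds to the lithium carboxylate (Parham cyclisation); aqueous work-up should release 14.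

2. Step 6 (Mitsunobu etherification). What may go wrong: ionisation of the electron-rich benzylic alkoxyphosphonium with erosion of enantiopurity, β-elimination to the cinnamate, or incomplete discrimination between the two hydroxyls of 7. Fallback (catalyst-controlled allylic etherification that sets C2 and the O1–C2 bond together; sets out from 7, returns at 11): commercial (2E)-3-(3,4-dimethoxyphenyl)prop-2-en-1-ol with methyl chloroformate and pyridine gives methyl (2E)-3-(3,4-dimethoxyphenyl)prop-2-en-1-yl carbonate F7. The monosodium phenoxide of 7 (NaH, 1 equiv) with F7, [Ir(cod)Cl]2 and a BINOL-derived bis(1-phenylethyl)amine phosphoramidite (ligand enantiomer chosen for the S ether) in THF should give the branched ether 3-{[(1S)-1-(3,4-dimethoxyphenyl)prop-2-en-1-yl]oxy}-2,6-bis(3-methylbut-2-en-1-yl)phenol F8. 9-BBN (2.5 equiv, THF), which adds to the terminal alkene only and also borylates the phenol, gives the bis-borylated organoborane F9; NaBO3·4H2O then gives (3S)-3-(3,4-dimethoxyphenyl)-3-[3-hydroxy-2,4-bis(3-methylbut-2-en-1-yl)phenoxy]propan-1-ol F10. Dess–Martin oxidation (NaHCO3 buffer) gives the corresponding (3S)-propanal F11, and Pinnick oxidation (NaClO2, NaH2PO4, 2-methylbut-2-ene) gives 11.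

3. Step 7 (saponification). What may go wrong: base-induced β-elimination of the ring-A aryloxide (E1cB), which would cleave the ether or, after re-addition, scramble C2. Fallback (ester removed without base; sets out from 8, returns at 11): transesterification of 8 with allyl alcohol (DMAP cat., toluene, reflux) gives prop-2-en-1-yl 3-(3,4-dimethoxyphenyl)-3-oxopropanoate F12. Transfer hydrogenation as in step 5 gives prop-2-en-1-yl (3R)-3-(3,4-dimethoxyphenyl)-3-hydroxypropanoate F13, and Mitsunobu coupling with 7 as in step 6 gives prop-2-en-1-yl (3S)-3-(3,4-dimethoxyphenyl)-3-[3-hydroxy-2,4-bis(3-methylbut-2-en-1-yl)phenoxy]propanoate F14. Pd(PPh3)4 (cat.) and morpholine in THF at rt then transfer the allyl group to the amine and give 11.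

Further compounds
F1 | step 8 | [2,4-bis(methoxymethoxy)-3,5-bis(3-methylbut-2-en-1-yl)phenyl]lithium | [Li]c1cc(CC=C(C)C)c(OCOC)c(CC=C(C)C)c1OCOC
F2 | step 8 | 1-iodo-2,4-bis(methoxymethoxy)-3,5-bis(3-methylbut-2-en-1-yl)benzene | Ic1cc(CC=C(C)C)c(OCOC)c(CC=C(C)C)c1OCOC
F3 | step 8 | 4-iodo-2,6-bis(3-methylbut-2-en-1-yl)benzene-1,3-diol | Oc1c(I)cc(CC=C(C)C)c(O)c1CC=C(C)C
F4 | step 8 | ethyl (3S)-3-(3,4-dimethoxyphenyl)-3-[3-hydroxy-6-iodo-2,4-bis(3-methylbut-2-en-1-yl)phenoxy]propanoate | CCOC(=O)C[C@H](Oc1c(I)cc(CC=C(C)C)c(O)c1CC=C(C)C)c1ccc(OC)c(OC)c1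
F5 | step 8 | (3S)-3-(3,4-dimethoxyphenyl)-3-[3-hydroxy-6-iodo-2,4-bis(3-methylbut-2-en-1-yl)phenoxy]propanoic acid | OC(=O)C[C@H](Oc1c(I)cc(CC=C(C)C)c(O)c1CC=C(C)C)c1ccc(OC)c(OC)c1
F6 | step 8 | lithium (3S)-3-(3,4-dimethoxyphenyl)-3-[6-lithio-3-(lithiooxy)-2,4-bis(3-methylbut-2-en-1-yl)phenoxy]propanoate | [Li]OC(=O)C[C@H](Oc1c([Li])cc(CC=C(C)C)c(O[Li])c1CC=C(C)C)c1ccc(OC)c(OC)c1
F7 | step 6 | methyl (2E)-3-(3,4-dimethoxyphenyl)prop-2-en-1-yl carbonate | COC(=O)OC/C=C/c1ccc(OC)c(OC)c1
F8 | step 6 | 3-{[(1S)-1-(3,4-dimethoxyphenyl)prop-2-en-1-yl]oxy}-2,6-bis(3-methylbut-2-en-1-yl)phenol | C=C[C@H](Oc1ccc(CC=C(C)C)c(O)c1CC=C(C)C)c1ccc(OC)c(OC)c1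
F9 | step 6 | 9-[(3S)-3-(3,4-dimethoxyphenyl)-3-{3-[(9-borabicyclo[3.3.1]nonan-9-yl)oxy]-2,4-bis(3-methylbut-2-en-1-yl)phenoxy}propyl]-9-borabicyclo[3.3.1]nonane | B1(C2CCCC1CCC2)CC[C@H](Oc1ccc(CC=C(C)C)c(OB2C3CCCC2CCC3)c1CC=C(C)C)c1ccc(OC)c(OC)c1
F10 | step 6 | (3S)-3-(3,4-dimethoxyphenyl)-3-[3-hydroxy-2,4-bis(3-methylbut-2-en-1-yl)phenoxy]propan-1-ol | OCC[C@H](Oc1ccc(CC=C(C)C)c(O)c1CC=C(C)C)c1ccc(OC)c(OC)c1
F11 | step 6 | (3S)-3-(3,4-dimethoxyphenyl)-3-[3-hydroxy-2,4-bis(3-methylbut-2-en-1-yl)phenoxy]propanal | O=CC[C@H](Oc1ccc(CC=C(C)C)c(O)c1CC=C(C)C)c1ccc(OC)c(OC)c1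
F12 | step 7 | prop-2-en-1-yl 3-(3,4-dimethoxyphenyl)-3-oxopropanoate | C=CCOC(=O)CC(=O)c1ccc(OC)c(OC)c1
F13 | step 7 | prop-2-en-1-yl (3R)-3-(3,4-dimethoxyphenyl)-3-hydroxypropanoate | C=CCOC(=O)C[C@@H](O)c1ccc(OC)c(OC)c1
F14 | step 7 | prop-2-en-1-yl (3S)-3-(3,4-dimethoxyphenyl)-3-[3-hydroxy-2,4-bis(3-methylbut-2-en-1-yl)phenoxy]propanoate | C=CCOC(=O)C[C@H](Oc1ccc(CC=C(C)C)c(O)c1CC=C(C)C)c1ccc(OC)c(OC)c1
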